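**Retrosynthetic overview**

1. The target is cut at the ester between the two halves: left-half acid 33 (both CH2OH groups as TBS ethers) plus right-half diol 23 (acid as tert-butyl ester); Yamaguchi esterification at the primary hydroxyl, then one acidolysis.
2. Right half (2-benzoxepine numbering: C1 lactone C=O, O2, C3, C4, C5, C5a, C6 bearing isopropyl, C7, C8, C9 carbinol, C9a): the oxepinone ring is closed last by ring-closing metathesis (C4=C5); C5a and C6 are set by hydroxyl-directed syn-hydroformylation of a cyclohexene (temporary lactol ring); the carbocycle itself comes from a Diels–Alder reaction that forms C7–C8 and C9–C9a.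
3. Enabling feature: ring carbon C9 carries both an oxygen and a CH2O carbon and sits between C8H2 and C9a, so C8–C9 is a masked 2-oxyacrylic acid (captodative alkene); C9a–C5a–C6–C7, taken with C5a=C6 as an alkene, is a 1-CH2O-3-isopropyl-1,3-diene. The carbocycle is therefore the [4+2] adduct of dienyl acetate 10 and the lactic-acid-derived dioxolanone 5, whose ring is a temporary ring that fixes C9 and C9a and is cleaved afterwards.
4. Left half: (R)-cryptone 26 (organocatalytic Michael addition, aldol condensation), trans vinyl addition with enol triflate formation, ozonolysis, bromo-Wittig olefination, double Stille hydroxymethylation.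
5. Order of ring formation: right-half cyclohexene (step 8), temporary lactol (step 11), oxepinone (step 15); left-half cyclohexenone (step 18).

Key step: step 8

Assumption: the structure is taken exactly as drawn, so the isopropyl- and side-chain-bearing ring carbons of the left half belong to the enantiomeric series of those of the right half, and each half is made from its own chiral source.

Step 1
Reactants: 1 (S)-lactic acid; 2 pivalaldehyde
Product: 3 (2S,5S)-2-tert-butyl-5-methyl-1,3-dioxolan-4-one
Conditions: TsOH·H2O (cat.), H2SO4 (cat.), pentane, reflux, Dean–Stark; recrystallisation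
Reagents that add atoms: none
Why: Acid-catalysed acetalisation with azeotropic removal of water should give the dioxolanone, the lactate stereocentre steering the new acetal carbon mainly to the cis (2S,5S) isomer under thermodynamic control, which crystallisation should upgrade.

Step 2
Reactants: 3 (2S,5S)-2-tert-butyl-5-methyl-1,3-dioxolan-4-one
Product: 4 5-bromo-2-tert-butyl-5-methyl-1,3-dioxolan-4-one (acetal carbon as in 3; C5 epimers)
Conditions: NBS, AIBN (cat.), CCl4, reflux
Reagents that add atoms: N-bromosuccinimide, O=C1CCC(=O)N1Br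
Why: Radical bromination (Wohl–Ziegler type) should take place only at the tertiary, captodatively stabilised C5–H; the acetal carbon, the stereocentre that is carried on, is not touched.

Step 3
Reactants: 4 5-bromo-2-tert-butyl-5-methyl-1,3-dioxolan-4-one
Product: 5 (2S)-2-tert-butyl-5-methylidene-1,3-dioxolan-4-one
Conditions: Et3N, CH2Cl2, 0 °C to rt
Reagents that add atoms: none
Why: Base-induced dehydrobromination (E2) should give the exocyclic alkene and leave the tert-butyl acetal carbon as the single stereocentre (2S).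

Step 4
Reactants: 6 3-methylbutanal
Product: 7 3-methyl-2-methylidenebutanal
Conditions: 37% aq. CH2O, pyrrolidine (10 mol%), propionic acid (10 mol%), iPrOH, 45 °C
Reagents that add atoms: formaldehyde, C=O
Why: Amine/acid-catalysed Mannich condensation–elimination (α-methylenation of an aldehyde) should install the terminal methylene; no stereocentre is formed.

Step 5
Reactants: 7 3-methyl-2-methylidenebutanal
Product: 8 ethyl (2E)-5-methyl-4-methylidenehex-2-enoate
Conditions: Ph3P=CHCO2Et, CH2Cl2, rt
Reagents that add atoms: ethyl (triphenylphosphoranylidene)acetate, CCOC(=O)C=P(c1ccccc1)(c1ccccc1)c1ccccc1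
Why: Wittig olefination with a stabilised ylide should give the E-dienoate selectively.

Step 6
Reactants: 8 ethyl (2E)-5-methyl-4-methylidenehex-2-enoate
Product: 9 (2E)-5-methyl-4-methylidenehex-2-en-1-ol
Conditions: iBu2AlH (2.2 equiv), CH2Cl2, −78 °C; aq. potassium sodium tartrate
Reagents that add atoms: none
Why: 1,2-Reduction of the conjugated ester by iBu2AlH at low temperature should give the allylic alcohol without touching the diene.

Step 7
Reactants: 9 (2E)-5-methyl-4-methylidenehex-2-en-1-ol
Product: 10 (2E)-5-methyl-4-methylidenehex-2-en-1-yl acetate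
Conditions: Ac2O, pyridine, DMAP (cat.), CH2Cl2, 0 °C to rt
Reagents that add atoms: acetic anhydride, CC(=O)OC(C)=O
Why: Acetylation (nucleophilic acyl substitution) masks the hydroxyl so that it can neither hydrogen-bond to nor be acylated by the dienophile in the next step.

Step 8
Reactants: 10 (2E)-5-methyl-4-methylidenehex-2-en-1-yl acetate; 5 (2S)-2-tert-butyl-5-methylidene-1,3-dioxolan-4-one
Product: 11 [(2S,5R,6R)-2-tert-butyl-4-oxo-8-(propan-2-yl)-1,3-dioxaspiro[4.5]dec-7-en-6-yl]methyl acetate
Conditions: toluene (1 M), 2,6-di-tert-butyl-4-methylphenol (cat.), 110 °C, sealed tube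
Reagents that add atoms: none
Why: Concerted, asynchronous [4π+2π] cycloaddition of the s-cis diene 10 to the captodative exocyclic alkene of 5; the closest known reaction type is the exo-selective Diels–Alder reaction of 2-tert-butyl-5-methylene-1,3-dioxolan-4-one with cyclic and acyclic dienes. The cyclohexene ring is closed intermolecularly in the suprafacial [4+2] mode, and the spiro junction is created at the same time. The quaternary carbon (future C9) is set by approach of the diene to the alkene face anti to the tert-butyl group of the dioxolanone; the neighbouring CH(CH2OAc) carbon (future C9a) is set by the exo orientation of the lactone carbonyl together with the E geometry of the diene, which places CH2OAc cis to the ring oxygen. Three selectivities are needed: regiochemistry, secured because the 1-CH2OAc and the 3-isopropyl substituents of the diene both direct the substituted dienophile carbon to the CH2OAc-bearing terminus ("ortho" and "para" preferences reinforce each other); exo selectivity, secured by the s-cis-locked α-oxy lactone; and face selectivity, secured by the tert-butyl acetal.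

Step 9
Reactants: 11 Diels–Alder adduct
Product: 12 (1R,2R)-1,2-bis(hydroxymethyl)-4-(propan-2-yl)cyclohex-3-en-1-ol
Conditions: LiAlH4, THF, 0 °C to rt; H2O, aq. NaOH work-up
Reagents that add atoms: none
Why: Hydride reduction should open the acylal (lactone carbonyl to CH2OH, acetal carbon lost as neopentyl alcohol) and cleave the acetate, leaving both stereocentres and the alkene untouched.

Step 10
Reactants: 12 (1R,2R)-1,2-bis(hydroxymethyl)-4-(propan-2-yl)cyclohex-3-en-1-ol
Product: 13 [(5R,6R)-2,2-dimethyl-8-(propan-2-yl)-1,3-dioxaspiro[4.5]dec-7-en-6-yl]methanol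
Conditions: 2,2-dimethoxypropane, PPTS (cat.), CH2Cl2, rt
Reagents that add atoms: 2,2-dimethoxypropane, COC(C)(C)OC
Why: Acid-catalysed transacetalisation under thermodynamic control should select the 1,2-diol (five-membered dioxolane) over the 1,3-diol and so leave the primary homoallylic hydroxyl free as the directing group.

Step 11
Reactants: 13 [(5R,6R)-2,2-dimethyl-8-(propan-2-yl)-1,3-dioxaspiro[4.5]dec-7-en-6-yl]methanol
Product: 15 2,2-dimethyl-7'-(propan-2-yl)hexahydro-1'H-spiro[[1,3]dioxolane-4,4'-[2]benzofuran]-1'-ol (cis-fused lactol; anomer mixture), via hydroxy aldehyde 14 (not isolated)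
Conditions: CO/H2 (1:1, 40 bar), Rh(acac)(CO)2 (2 mol%), Ph2POMe (20 mol%), 4 Å molecular sieves, THF, 60 °C
Reagents that add atoms: carbon monoxide, [C-]#[O+]
Why: Proposed new method: reversible exchange of Ph2POMe with the primary homoallylic alcohol should give a substrate-bound phosphinite that chelates rhodium and delivers Rh–H to the nearer alkene carbon from the CH2O face (six-membered chelate), so that syn hydrometalation puts H on the isopropyl-bearing carbon and, after CO insertion with retention and hydrogenolysis, the formyl group on the neighbouring carbon cis to CH2OH (trapped as the cis-fused lactol), which sets both new stereocentres (isopropyl trans to formyl through syn addition, formyl cis to CH2OH through intramolecular delivery); the closest known reaction type is the phosphinite-directed, branched-selective hydroformylation of homoallylic alcohols with 1,2-disubstituted alkenes, and the undirected syn-hydroformylation of 1-methylcyclohexene shows that a trisubstituted ring alkene takes the formyl group only at its CH carbon.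

Step 12
Reactants: 15 cis-fused lactol
Product: 16 [(5R,6R,7S,8S)-7-ethenyl-2,2-dimethyl-8-(propan-2-yl)-1,3-dioxaspiro[4.5]decan-6-yl]methanol
Conditions: Ph3PCH3Br (3 equiv), KOtBu (3 equiv), THF, 0 °C to rt
Reagents that add atoms: methyltriphenylphosphonium bromide, C[P+](c1ccccc1)(c1ccccc1)c1ccccc1.[Br-]
Why: Wittig methylenation of the lactol through its open hydroxy aldehyde form should give the vinyl group and release the primary alcohol; no stereocentre is formed, and the fast olefination should outrun epimerisation of the α-carbon.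

Step 13
Reactants: 16 vinyl alcohol
Product: 18 (5R,6S,7S,8S)-7-ethenyl-2,2-dimethyl-8-(propan-2-yl)-1,3-dioxaspiro[4.5]decane-6-carboxylic acid, via aldehyde 17 (not isolated)
Conditions: TEMPO (20 mol%), PhI(OAc)2 (2.2 equiv), MeCN/pH 7 aqueous buffer (1:1), rt
Reagents that add atoms: water, O
Why: Oxoammonium (TEMPO) oxidation with PhI(OAc)2 in aqueous acetonitrile should take the primary alcohol through the aldehyde hydrate to the acid without touching the vinyl group or the acetonide, and fast enough to keep the α-stereocentre.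

Step 14
Reactants: 18 carboxylic acid; 19 tert-butyl 2-(bromomethyl)prop-2-enoate
Product: 21 2-(tert-butoxycarbonyl)prop-2-en-1-yl (5R,6S,7S,8S)-7-ethenyl-2,2-dimethyl-8-(propan-2-yl)-1,3-dioxaspiro[4.5]decane-6-carboxylate, via potassium carboxylate 20 (not isolated)
Conditions: K2CO3, DMF, 0 °C to rt
Reagents that add atoms: none
Why: O-Alkylation of the carboxylate by the allylic bromide (SN2 and SN2′ give the same ester) should proceed under conditions too mild to epimerise the α-carbon.

Step 15
Reactants: 21 diene ester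
Product: 22 acetonide of 23: tert-butyl 2,2-dimethyl-1'-oxo-6'-(propan-2-yl)-1',3',5a',6',7',8'-hexahydro-9a'H-spiro[[1,3]dioxolane-4,9'-[2]benzoxepine]-4'-carboxylate (stereocentres as in 23)
Conditions: second-generation Hoveyda–Grubbs catalyst RuCl2(H2IMes)(=CH-C6H4-2-OiPr) (10 mol%), toluene (2 mM), 80 °C
Reagents that add atoms: none
Why: Ring-closing metathesis between the vinyl group and the 1,1-disubstituted acrylate alkene should close the seven-membered lactone with loss of ethene, the ring forcing the required geometry of the trisubstituted alkene (ring carbon cis to CH2O).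

Step 16
Reactants: 22 lactone acetonide
Product: 23 tert-butyl (5aR,6S,9R,9aS)-9-hydroxy-9-(hydroxymethyl)-1-oxo-6-(propan-2-yl)-1,3,5a,6,7,8,9,9a-octahydro-2-benzoxepine-4-carboxylate
Conditions: AcOH/H2O (4:1), 40 °C
Reagents that add atoms: none
Why: Mild acid hydrolysis of the acetonide should free the tertiary/primary diol while the tert-butyl ester and the lactone survive.

Step 17
Reactants: 6 3-methylbutanal; 24 but-3-en-2-one
Product: 25 (2R)-5-oxo-2-(propan-2-yl)hexanal
Conditions: (R)-2-[diphenyl(trimethylsilyloxy)methyl]pyrrolidine (5 mol%), ethyl 3,4-dihydroxybenzoate (20 mol%), neat, 4 °C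
Reagents that add atoms: none
Why: Enamine-catalysed Michael addition, in which the diphenyl(silyloxy)methyl group of the (R)-catalyst shields one face of the E-enamine, should set the (R) stereocentre α to the aldehyde.

Step 18
Reactants: 25 (2R)-5-oxo-2-(propan-2-yl)hexanal
Product: 26 (4R)-4-(propan-2-yl)cyclohex-2-en-1-one
Conditions: 0.1 M aq. KOH, Bu4NOH (cat.), Et2O/THF, reflux
Reagents that add atoms: none
Why: Intramolecular aldol condensation (methyl ketone enolate onto the aldehyde, then dehydration) should close the cyclohexenone faster than the α-branched aldehyde enolises, so the stereocentre is kept.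

Step 19
Reactants: 26 (4R)-4-(propan-2-yl)cyclohex-2-en-1-one
Product: 28 (3R,4R)-3-ethenyl-4-(propan-2-yl)cyclohex-1-en-1-yl trifluoromethanesulfonate, via magnesium enolate 27 (not isolated)
Conditions: CH2=CHMgBr, CuBr·SMe2 (10 mol%), THF, −40 °C; then N-(5-chloro-2-pyridyl)bis(trifluoromethanesulfonimide), −78 °C to rt
Reagents that add atoms: vinylmagnesium bromide, C=C[Mg]Br; N-(5-chloro-2-pyridyl)bis(trifluoromethanesulfonimide), O=S(=O)(N(c1ccc(Cl)cn1)S(=O)(=O)C(F)(F)F)C(F)(F)F
Why: Copper-catalysed conjugate addition of the vinyl Grignard reagent should occur anti to the adjacent isopropyl group (trans product, new stereocentre under substrate control), and O-triflation of the regiodefined enolate fixes the alkene position.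

Step 20
Reactants: 28 enol triflate
Product: 29 (3R,4R)-3-formyl-4-(propan-2-yl)cyclohex-1-en-1-yl trifluoromethanesulfonate
Conditions: O3, CH2Cl2/MeOH, −78 °C (indicator dye); then Me2S
Reagents that add atoms: ozone, [O-][O+]=O
Why: Ozonolysis should cleave the electron-richer monosubstituted vinyl group selectively, the triflyloxy-substituted alkene being strongly deactivated; reductive work-up gives the aldehyde without loss of the adjacent stereocentre.

Step 21
Reactants: 29 aldehyde
Product: 30 ethyl (2Z)-2-bromo-3-[(1R,6R)-6-(propan-2-yl)-3-(trifluoromethanesulfonyloxy)cyclohex-2-en-1-yl]prop-2-enoate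
Conditions: Ph3P=CHCO2Et, NBS, CH2Cl2, −20 °C; then 29, −20 °C to rt
Reagents that add atoms: ethyl (triphenylphosphoranylidene)acetate, CCOC(=O)C=P(c1ccccc1)(c1ccccc1)c1ccccc1; N-bromosuccinimide, O=C1CCC(=O)N1Br
Why: Tandem bromination–Wittig olefination (the bromo ylide is formed in the flask) should give the (Z)-α-bromo enoate, the ester trans to the ring carbon as is usual for stabilised ylides.

Step 22
Reactants: 30 bromo enoate triflate
Product: 31 ethyl (2E)-2-(hydroxymethyl)-3-[(1R,6R)-3-(hydroxymethyl)-6-(propan-2-yl)cyclohex-2-en-1-yl]prop-2-enoate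
Conditions: Bu3SnCH2OH (2.6 equiv), Pd(PPh3)4 (10 mol%), LiCl, dioxane, 100 °C
Reagents that add atoms: (tributylstannyl)methanol, CCCC[Sn](CCCC)(CCCC)CO
Why: Stille (Migita–Kosugi–Stille) cross-coupling with the hydroxymethyl stannane should replace both the alkenyl triflate and the alkenyl bromide with retention of alkene position and geometry, which gives the ring carbon cis to CH2OH.

Step 23
Reactants: 31 diol ester
Product: 32 ethyl (2E)-2-{[(tert-butyldimethylsilyl)oxy]methyl}-3-[(1R,6R)-3-{[(tert-butyldimethylsilyl)oxy]methyl}-6-(propan-2-yl)cyclohex-2-en-1-yl]prop-2-enoate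
Conditions: TBSCl, imidazole, DMF, rt
Reagents that add atoms: tert-butyldimethylsilyl chloride, CC(C)(C)[Si](C)(C)Cl
Why: Silylation of both primary hydroxyls protects them for the esterification.

Step 24
Reactants: 32 bis-silyl ether ester
Product: 33 (2E)-2-{[(tert-butyldimethylsilyl)oxy]methyl}-3-[(1R,6R)-3-{[(tert-butyldimethylsilyl)oxy]methyl}-6-(propan-2-yl)cyclohex-2-en-1-yl]prop-2-enoic acid
Conditions: LiOH·H2O, THF/MeOH/H2O, 40 °C; then 1 M HCl to pH 4, 0 °C
Reagents that add atoms: lithium hydroxide, [Li+].[OH-]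
Why: Saponification of the ethyl ester should leave the silyl ethers intact; brief mild acidification gives the free acid.

Step 25
Reactants: 33 left-half acid; 23 right-half diol
Product: 35 tert-butyl ester and bis-TBS ether of the target, via mixed anhydride 34 (not isolated)
Conditions: 2,4,6-trichlorobenzoyl chloride, Et3N, THF, rt; then 23, DMAP, toluene, 0 °C to rt
Reagents that add atoms: none
Why: Yamaguchi esterification through the mixed anhydride should acylate the primary hydroxyl only, the tertiary hydroxyl being too hindered; no stereocentre is affected.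

Step 26
Reactants: 35 protected dimer
Product: 36 target compound
Conditions: CF3CO2H/CH2Cl2/H2O (25:70:5), 0 °C to rt; aq. NaHCO3 wash, then pH 4
Reagents that add atoms: none
Why: Acidolysis should cleave the tert-butyl ester (loss of 2-methylpropene) and both primary silyl ethers in one operation, and the hydrogencarbonate wash should hydrolyse any trifluoroacetate esters while lactone and ester links stay intact.

**Compound list**

1 | (S)-lactic acid | C[C@H](O)C(=O)O | starting material
2 | pivalaldehyde (2,2-dimethylpropanal) | CC(C)(C)C=O | starting material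
3 | (2S,5S)-2-tert-butyl-5-methyl-1,3-dioxolan-4-one (cis) | CC(C)(C)[C@H]1O[C@@H](C)C(=O)O1 | intermediate
4 | 5-bromo-2-tert-butyl-5-methyl-1,3-dioxolan-4-one (acetal carbon as in 3, C5 epimers) | CC(C)(C)[C@H]1OC(C)(Br)C(=O)O1 | intermediate
5 | (2S)-2-tert-butyl-5-methylidene-1,3-dioxolan-4-one | CC(C)(C)[C@H]1OC(=C)C(=O)O1 | intermediate
6 | 3-methylbutanal | CC(C)CC=O | starting material
7 | 3-methyl-2-methylidenebutanal | CC(C)C(=C)C=O | intermediate
8 | ethyl (2E)-5-methyl-4-methylidenehex-2-enoate | CCOC(=O)/C=C/C(=C)C(C)C | intermediate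
9 | (2E)-5-methyl-4-methylidenehex-2-en-1-ol | OC/C=C/C(=C)C(C)C | intermediate
10 | (2E)-5-methyl-4-methylidenehex-2-en-1-yl acetate | CC(=O)OC/C=C/C(=C)C(C)C | intermediate
11 | [(2S,5R,6R)-2-tert-butyl-4-oxo-8-(propan-2-yl)-1,3-dioxaspiro[4.5]dec-7-en-6-yl]methyl acetate | CC(=O)OC[C@H]1C=C(C(C)C)CC[C@@]12O[C@H](C(C)(C)C)OC2=O | intermediate
12 | (1R,2R)-1,2-bis(hydroxymethyl)-4-(propan-2-yl)cyclohex-3-en-1-ol | OC[C@H]1C=C(C(C)C)CC[C@]1(O)CO | intermediate
13 | [(5R,6R)-2,2-dimethyl-8-(propan-2-yl)-1,3-dioxaspiro[4.5]dec-7-en-6-yl]methanol | OC[C@H]1C=C(C(C)C)CC[C@]12COC(C)(C)O2 | intermediate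
14 | (5R,6R,7S,8S)-6-(hydroxymethyl)-2,2-dimethyl-8-(propan-2-yl)-1,3-dioxaspiro[4.5]decane-7-carbaldehyde | CC1(C)OC[C@@]2(O1)CC[C@@H](C(C)C)[C@H](C=O)[C@@H]2CO | intermediate
15 | 2,2-dimethyl-7'-(propan-2-yl)hexahydro-1'H-spiro[[1,3]dioxolane-4,4'-[2]benzofuran]-1'-ol (cis-fused lactol of 14, anomer mixture) | CC1(C)OC[C@@]2(O1)CC[C@@H](C(C)C)[C@@H]3C(O)OC[C@H]23 | intermediate
16 | [(5R,6R,7S,8S)-7-ethenyl-2,2-dimethyl-8-(propan-2-yl)-1,3-dioxaspiro[4.5]decan-6-yl]methanol | CC1(C)OC[C@@]2(O1)CC[C@@H](C(C)C)[C@H](C=C)[C@@H]2CO | intermediate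
17 | (5R,6S,7S,8S)-7-ethenyl-2,2-dimethyl-8-(propan-2-yl)-1,3-dioxaspiro[4.5]decane-6-carbaldehyde | CC1(C)OC[C@@]2(O1)CC[C@@H](C(C)C)[C@H](C=C)[C@@H]2C=O | intermediate
18 | (5R,6S,7S,8S)-7-ethenyl-2,2-dimethyl-8-(propan-2-yl)-1,3-dioxaspiro[4.5]decane-6-carboxylic acid | CC1(C)OC[C@@]2(O1)CC[C@@H](C(C)C)[C@H](C=C)[C@@H]2C(=O)O | intermediate
19 | tert-butyl 2-(bromomethyl)prop-2-enoate | C=C(CBr)C(=O)OC(C)(C)C | starting material
20 | potassium salt of 18 | CC1(C)OC[C@@]2(O1)CC[C@@H](C(C)C)[C@H](C=C)[C@@H]2C(=O)[O-].[K+] | intermediate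
21 | 2-(tert-butoxycarbonyl)prop-2-en-1-yl (5R,6S,7S,8S)-7-ethenyl-2,2-dimethyl-8-(propan-2-yl)-1,3-dioxaspiro[4.5]decane-6-carboxylate | CC1(C)OC[C@@]2(O1)CC[C@@H](C(C)C)[C@H](C=C)[C@@H]2C(=O)OCC(=C)C(=O)OC(C)(C)C | intermediate
22 | acetonide of 23 (spiro-dioxolane on the 9-hydroxy-9-hydroxymethyl unit) | CC1(C)OC[C@@]2(O1)CC[C@@H](C(C)C)[C@@H]3C=C(C(=O)OC(C)(C)C)COC(=O)[C@@H]32 | intermediate
23 | tert-butyl (5aR,6S,9R,9aS)-9-hydroxy-9-(hydroxymethyl)-1-oxo-6-(propan-2-yl)-1,3,5a,6,7,8,9,9a-octahydro-2-benzoxepine-4-carboxylate | OC[C@@]1(O)CC[C@@H](C(C)C)[C@@H]2C=C(C(=O)OC(C)(C)C)COC(=O)[C@@H]21 | intermediate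
24 | but-3-en-2-one | CC(=O)C=C | starting material
25 | (2R)-5-oxo-2-(propan-2-yl)hexanal | CC(=O)CC[C@@H](C=O)C(C)C | intermediate
26 | (4R)-4-(propan-2-yl)cyclohex-2-en-1-one ((R)-cryptone) | CC(C)[C@H]1CCC(=O)C=C1 | intermediate
27 | bromomagnesium (3R,4R)-3-ethenyl-4-(propan-2-yl)cyclohex-1-en-1-olate | CC(C)[C@H]1CCC(O[Mg]Br)=C[C@@H]1C=C | intermediate
28 | (3R,4R)-3-ethenyl-4-(propan-2-yl)cyclohex-1-en-1-yl trifluoromethanesulfonate | CC(C)[C@H]1CCC(OS(=O)(=O)C(F)(F)F)=C[C@@H]1C=C | intermediate
29 | (3R,4R)-3-formyl-4-(propan-2-yl)cyclohex-1-en-1-yl trifluoromethanesulfonate | CC(C)[C@H]1CCC(OS(=O)(=O)C(F)(F)F)=C[C@@H]1C=O | intermediate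
30 | ethyl (2Z)-2-bromo-3-[(1R,6R)-6-(propan-2-yl)-3-(trifluoromethanesulfonyloxy)cyclohex-2-en-1-yl]prop-2-enoate | CC(C)[C@H]1CCC(OS(=O)(=O)C(F)(F)F)=C[C@@H]1/C=C(\Br)C(=O)OCC | intermediate
31 | ethyl (2E)-2-(hydroxymethyl)-3-[(1R,6R)-3-(hydroxymethyl)-6-(propan-2-yl)cyclohex-2-en-1-yl]prop-2-enoate | CC(C)[C@H]1CCC(CO)=C[C@@H]1/C=C(\CO)C(=O)OCC | intermediate
32 | bis(tert-butyldimethylsilyl) ether of 31 | CC(C)[C@H]1CCC(CO[Si](C)(C)C(C)(C)C)=C[C@@H]1/C=C(\CO[Si](C)(C)C(C)(C)C)C(=O)OCC | intermediate
33 | (2E)-2-{[(tert-butyldimethylsilyl)oxy]methyl}-3-[(1R,6R)-3-{[(tert-butyldimethylsilyl)oxy]methyl}-6-(propan-2-yl)cyclohex-2-en-1-yl]prop-2-enoic acid | CC(C)[C@H]1CCC(CO[Si](C)(C)C(C)(C)C)=C[C@@H]1/C=C(\CO[Si](C)(C)C(C)(C)C)C(=O)O | intermediate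
34 | mixed anhydride of 33 with 2,4,6-trichlorobenzoic acid | CC(C)[C@H]1CCC(CO[Si](C)(C)C(C)(C)C)=C[C@@H]1/C=C(\CO[Si](C)(C)C(C)(C)C)C(=O)OC(=O)c1c(Cl)cc(Cl)cc1Cl | intermediate
35 | target with the carboxylic acid as tert-butyl ester and both left-half hydroxyls as TBS ethers | CC(C)[C@H]1CCC(CO[Si](C)(C)C(C)(C)C)=C[C@@H]1/C=C(\CO[Si](C)(C)C(C)(C)C)C(=O)OC[C@@]1(O)CC[C@@H](C(C)C)[C@@H]2C=C(C(=O)OC(C)(C)C)COC(=O)[C@@H]21 | intermediate
36 | CNP0361406.3 | CC(C)[C@H]1CCC(CO)=C[C@@H]1/C=C(\CO)C(=O)OC[C@@]1(O)CC[C@@H](C(C)C)[C@@H]2C=C(C(=O)O)COC(=O)[C@@H]21 | target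

**Step count and risks**

Total steps: 26. Longest linear sequence: 15 steps (6, then steps 4 to 16, then steps 25 and 26).

Steps most likely to fail:

1. Step 11 (Proposed new method). The trisubstituted ring alkene may insert too slowly into Rh–H, or isomerise, so that directed delivery from the hydroxymethyl face does not take place. The fallback uses known chemistry, sets out from 13 and comes back at 15. 13 would be silylated with chlorodimethylsilane/Et3N to the dimethylsilyl ether F1. Zerovalent platinum (Pt2[(CH2=CHSiMe2)2O]3) should then bring about intramolecular syn-hydrosilylation, known for trisubstituted alkenes of homoallylic alcohols, to the cis-fused oxasilolane F2, with silicon on the ring carbon next to the CH2O-bearing carbon and hydrogen on the isopropyl-bearing carbon from the same face. Tamao–Fleming oxidation (H2O2, KF, KHCO3) would give, with retention, the diol F3. The primary hydroxyl would be silylated (TBSCl, imidazole) to the silyl ether F4, and the secondary alcohol oxidised with Dess–Martin periodinane to the ketone F5. Base-free methylenation with Cp2TiMe2 would give the exocyclic alkene F6, and hydroboration with 9-BBN followed by NaBO3 the hydroxymethyl compound F7. Dess–Martin oxidation would give the aldehyde F8, and Bu4NF would remove the silyl group, the aldehyde equilibrating to the equatorial epimer that closes to lactol 15.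

2. Step 8. The cycloaddition may be sluggish, with polymerisation of the captodative alkene and erosion of exo and face selectivity at the temperature needed. The fallback sets out from 10 and comes back at 12. The diene would be combined at low temperature with separately prepared 1-formylvinyl benzoate F9 under a chiral primary ammonium salt (iminium activation; exo- and enantioselective Diels–Alder reactions of α-acyloxyacroleins are known) to give the formyl benzoate F10. LiAlH4 would then reduce the formyl group and cleave benzoate and acetate to triol 12.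

3. Step 15. Initiation at the hindered vinyl group may be poor, and intermolecular metathesis through the acrylate may compete with closure of the seven-membered ring. The fallback sets out from 15 and comes back at 22. Lactol 15 would be olefinated with the bromo ylide made in the flask from tert-butyl (triphenylphosphoranylidene)acetate and NBS to the (Z)-bromo enoate alcohol F11. TEMPO/PhI(OAc)2 oxidation would give the bromo enoate acid F12, and Stille coupling with Bu3SnCH2OH (Pd(PPh3)4) the hydroxy acid F13. Yamaguchi lactonisation at high dilution would then close the seven-membered lactone 22 through the C–O bond instead of the C=C bond.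

**Further compounds**

F1 | step 11 | dimethylsilyl ether of 13 | C[SiH](C)OC[C@H]1C=C(C(C)C)CC[C@]12COC(C)(C)O2
F2 | step 11 | cis-fused oxasilolane from intramolecular hydrosilylation of F1 | CC1(C)OC[C@@]2(O1)CC[C@@H](C(C)C)[C@@H]3[Si](C)(C)OC[C@H]23
F3 | step 11 | 6-(hydroxymethyl)-2,2-dimethyl-8-(propan-2-yl)-1,3-dioxaspiro[4.5]decan-7-ol (hydroxyl cis to CH2OH, trans to isopropyl) | CC1(C)OC[C@@]2(O1)CC[C@@H](C(C)C)[C@H](O)[C@@H]2CO
F4 | step 11 | primary TBS ether of F3 | CC1(C)OC[C@@]2(O1)CC[C@@H](C(C)C)[C@H](O)[C@@H]2CO[Si](C)(C)C(C)(C)C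
F5 | step 11 | ketone from F4 (7-oxo compound) | CC1(C)OC[C@@]2(O1)CC[C@@H](C(C)C)C(=O)[C@@H]2CO[Si](C)(C)C(C)(C)C
F6 | step 11 | 7-methylidene compound from F5 | CC1(C)OC[C@@]2(O1)CC[C@@H](C(C)C)C(=C)[C@@H]2CO[Si](C)(C)C(C)(C)C
F7 | step 11 | 7-(hydroxymethyl) compound from F6 | CC1(C)OC[C@@]2(O1)CC[C@@H](C(C)C)[C@H](CO)[C@@H]2CO[Si](C)(C)C(C)(C)C
F8 | step 11 | TBS ether of hydroxy aldehyde 14 | CC1(C)OC[C@@]2(O1)CC[C@@H](C(C)C)[C@H](C=O)[C@@H]2CO[Si](C)(C)C(C)(C)C
F9 | step 8 | 1-formylvinyl benzoate | C=C(C=O)OC(=O)c1ccccc1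
F10 | step 8 | (1R,6R)-6-(acetoxymethyl)-1-formyl-4-(propan-2-yl)cyclohex-3-en-1-yl benzoate | CC(=O)OC[C@H]1C=C(C(C)C)CC[C@@]1(C=O)OC(=O)c1ccccc1
F11 | step 15 | (Z)-bromo enoate alcohol (tert-butyl 2-bromo-3-substituted propenoate at the 7-position of the spiro acetonide, 6-hydroxymethyl) | CC1(C)OC[C@@]2(O1)CC[C@@H](C(C)C)[C@H](/C=C(\Br)C(=O)OC(C)(C)C)[C@@H]2CO
F12 | step 15 | (Z)-bromo enoate acid (6-carboxylic acid from F11) | CC1(C)OC[C@@]2(O1)CC[C@@H](C(C)C)[C@H](/C=C(\Br)C(=O)OC(C)(C)C)[C@@H]2C(=O)O
F13 | step 15 | hydroxy acid (2-hydroxymethyl enoate, seco acid of 22) | CC1(C)OC[C@@]2(O1)CC[C@@H](C(C)C)[C@H](/C=C(\CO)C(=O)OC(C)(C)C)[C@@H]2C(=O)O
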